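**Retrosynthetic overview**

1. Target ⇐ stoichiometry-controlled mono-O-sulfation of all-E (2R,3R,2'R,3'R)-nostoxanthin at the unhindered 3-OH (the 2-OH is neopentylic).
2. Nostoxanthin ⇐ double Wittig, C15 + C10 + C15: two equivalents of one diol phosphonium salt plus 2,7-dimethylocta-2,4,6-trienedial.
3. C15 salt ⇐ 3,4-dioxygenated 2,2,6-trimethylcyclohexanone (acetonide) + (E)-3-methylpent-2-en-4-yn-1-ol: acetylide addition, trans-reduction, PPh3·HBr with dehydration.
4. The carbocycle (the only ring built, used for both end groups) ⇐ intramolecular nitrile oxide–alkene [3+2] cycloaddition, then N–O cleavage and retro-aldol loss of CH2O.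
5. Acyclic oxime ⇐ D-pantolactone (supplies C-2 and the gem-dimethyl carbon) + methallyl bromide; chelation-controlled addition sets C-3.

Assumption: the target is the all-E 3-(hydrogen sulfate) of (2R,3R,2'R,3'R)-nostoxanthin, delivered in the acid form drawn (it is best stored as its sodium salt). None of the route has been run; the selectivities quoted are expectations from precedent.

**Route**

Step 1
Reactants: 1 D-(−)-pantolactone
Product: 2 (3R)-4,4-dimethyloxolane-2,3-diol (D-pantolactol; anomer mixture)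
Conditions: i-Bu2AlH (2.2 equiv), CH2Cl2, −78 °C; MeOH, then Na2SO4·10H2O
Reagents that add atoms: none
Why: Partial hydride reduction of a γ-lactone stops at the aluminium hemiacetal at −78 °C (the first equivalent only deprotonates the OH), and the bought stereocenter is untouched.

Step 2
Reactants: 2 (3R)-4,4-dimethyloxolane-2,3-diol; 3 3-bromo-2-methylprop-1-ene (methallyl bromide)
Product: 4 (3R,4R)-2,2,6-trimethylhept-6-ene-1,3,4-triol
Conditions: In powder (1.5 equiv), THF/H2O 1:1, sonication, rt, 16 h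
Reagents that add atoms: none
Why: Aqueous Barbier allylation of the open hydroxy-aldehyde form, in which indium chelated between the free α-hydroxyl and the carbonyl (Cram-chelate) delivers the allyl group syn, so the new carbinol center (R) is set by the pantolactone center.

Step 3
Reactants: 4 (3R,4R)-2,2,6-trimethylhept-6-ene-1,3,4-triol
Product: 5 2-[(4R,5R)-2,2-dimethyl-5-(2-methylprop-2-en-1-yl)-1,3-dioxolan-4-yl]-2-methylpropan-1-ol
Conditions: 2,2-dimethoxypropane, p-TsOH·H2O (cat.), acetone, rt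
Reagents that add atoms: 2,2-dimethoxypropane, COC(C)(C)OC
Why: Thermodynamic acetonide formation favours the trans-4,5-disubstituted dioxolane of the threo 1,2-diol and leaves the neopentyl primary OH free; the cis-dioxolane from any erythro triol is removed here by chromatography.

Step 4
Reactants: 5 2-[(4R,5R)-2,2-dimethyl-5-(2-methylprop-2-en-1-yl)-1,3-dioxolan-4-yl]-2-methylpropan-1-ol
Product: 6 2-[(4R,5R)-2,2-dimethyl-5-(2-methylprop-2-en-1-yl)-1,3-dioxolan-4-yl]-2-methylpropanal
Conditions: Dess–Martin periodinane, NaHCO3, CH2Cl2, rt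
Reagents that add atoms: none
Why: Dess–Martin oxidation of a primary alcohol to an aldehyde that has no α-hydrogen, so it cannot epimerise or enolise.

Step 5
Reactants: 6 2-[(4R,5R)-2,2-dimethyl-5-(2-methylprop-2-en-1-yl)-1,3-dioxolan-4-yl]-2-methylpropanal
Product: 7 (E)-2-[(4R,5R)-2,2-dimethyl-5-(2-methylprop-2-en-1-yl)-1,3-dioxolan-4-yl]-2-methylpropanal oxime
Conditions: NH2OH·HCl, NaOAc, EtOH/H2O, 50 °C
Reagents that add atoms: hydroxylamine hydrochloride, NO.Cl
Why: Oxime condensation; the buffered medium leaves the acetonide intact.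

Step 6
Reactants: 7 (E)-2-[(4R,5R)-2,2-dimethyl-5-(2-methylprop-2-en-1-yl)-1,3-dioxolan-4-yl]-2-methylpropanal oxime
Product: 9 (5R,6R)-5,6-(isopropylidenedioxy)-3a,7,7-trimethyl-3,3a,4,5,6,7-hexahydro-2,1-benzisoxazole (3a-epimers), via nitrile oxide 8 (not isolated)
Conditions: aq. NaOCl, Et3N (cat.), CH2Cl2 (0.02 M), 0 °C to rt
Reagents that add atoms: none
Why: Intramolecular nitrile oxide–alkene 1,3-dipolar cycloaddition closes the six-membered carbocycle (C-5/C-6 bond of the end group); the tether forces the fused regiochemistry and the neopentyl nitrile oxide resists dimerisation, while the new quaternary center is later destroyed.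

Step 7
Reactants: 9 (5R,6R)-5,6-(isopropylidenedioxy)-3a,7,7-trimethyl-3,3a,4,5,6,7-hexahydro-2,1-benzisoxazole
Product: 11 (3R,4R)-3,4-(isopropylidenedioxy)-2,2,6-trimethylcyclohexan-1-one (6-epimers), via hydroxymethyl ketone 10 (not isolated)
Conditions: H2 (1 atm), Raney Ni, B(OH)3, MeOH/H2O 5:1, rt; filter; K2CO3 (cat.), MeOH, 50 °C
Reagents that add atoms: water, O
Why: Hydrogenolysis of the N–O bond and hydrolysis of the imine give a β-hydroxy ketone whose quaternary α-carbon can only undergo retro-aldol loss of formaldehyde, relieving the strain of two flanking quaternary carbons; the diol centers cannot epimerise.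

Step 8
Reactants: 11 (3R,4R)-3,4-(isopropylidenedioxy)-2,2,6-trimethylcyclohexan-1-one; 12 (E)-3-methylpent-2-en-4-yn-1-ol
Product: 14 (2E)-5-[(3R,4R)-1-hydroxy-3,4-(isopropylidenedioxy)-2,2,6-trimethylcyclohexyl]-3-methylpent-2-en-4-yn-1-ol (epimers at C-1 and C-6 of the ring), via dilithio enynolate 13 (not isolated)
Conditions: 12, n-BuLi (2 equiv), THF, −78 to −20 °C; then 11, −78 °C to rt; H2O
Reagents that add atoms: none
Why: 1,2-Addition of a lithium acetylide to the hindered ketone; the new carbinol and the adjacent CH(Me) center are both removed in step 10.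

Step 9
Reactants: 14 (2E)-5-[(3R,4R)-1-hydroxy-3,4-(isopropylidenedioxy)-2,2,6-trimethylcyclohexyl]-3-methylpent-2-en-4-yn-1-ol
Product: 15 (2E,4E)-5-[(3R,4R)-1-hydroxy-3,4-(isopropylidenedioxy)-2,2,6-trimethylcyclohexyl]-3-methylpenta-2,4-dien-1-ol
Conditions: NaAlH2(OCH2CH2OMe)2, THF, 0 °C to rt; aq. NaOH
Reagents that add atoms: none
Why: Alkoxide-directed trans-hydroalumination of the propargylic alcohol gives the E-alkene only.

Step 10
Reactants: 15 (2E,4E)-5-[(3R,4R)-1-hydroxy-3,4-(isopropylidenedioxy)-2,2,6-trimethylcyclohexyl]-3-methylpenta-2,4-dien-1-ol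
Product: 16 [(2E,4E)-5-[(4R,5R)-4,5-dihydroxy-2,6,6-trimethylcyclohex-1-en-1-yl]-3-methylpenta-2,4-dien-1-yl]triphenylphosphonium bromide
Conditions: Ph3P·HBr (1.1 equiv), MeOH, rt; H2O
Reagents that add atoms: triphenylphosphine hydrobromide, Br.c1ccc(cc1)P(c1ccccc1)c1ccccc1
Why: Acid ionisation of the tertiary allylic alcohol followed by E1 loss of the ring proton gives the conjugated triene and allylic substitution puts phosphorus on the primary terminus (Wittig salt formation); the acidic methanol is expected to cleave the strained trans-acetonide in the same operation without touching the two carbinol centers.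

Step 11
Reactants: 16 the phosphonium bromide (2.1 equiv); 17 (2E,4E,6E)-2,7-dimethylocta-2,4,6-trienedial
Product: 19 all-E (2R,3R,2'R,3'R)-β,β-carotene-2,3,2',3'-tetrol (nostoxanthin), via phosphorus ylide 18 (not isolated)
Conditions: NaOMe, MeOH/CH2Cl2, 0 °C to rt; then reflux in EtOH (Z to E), crystallise
Reagents that add atoms: none
Why: Double Wittig olefination of the C10 dialdehyde with the semi-stabilised ylide tolerates the free diols; thermal isomerisation and crystallisation give the all-E polyene.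

Step 12
Reactants: 19 all-E (2R,3R,2'R,3'R)-β,β-carotene-2,3,2',3'-tetrol
Product: 20 (2R,3R,2'R,3'R)-2,3,2',3'-tetrahydroxy-β,β-carotene 3-(hydrogen sulfate) (CNP0229621.3)
Conditions: SO3·pyridine (1.0 equiv), pyridine, 0 °C, dark, Ar; H+-form cation-exchange resin, 0 °C; reverse-phase chromatography, recover 19
Reagents that add atoms: sulfur trioxide–pyridine complex, [O-]S(=O)(=O)[n+]1ccccc1
Why: O-Sulfation with an amine–SO3 complex goes to the less hindered 3-OH; the two 3-OH groups are symmetry-equivalent, so one equivalent gives the monosulfate as the main product (statistical ceiling about 50%) with recyclable tetrol and separable disulfate.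

**Compound list**

1 | D-(−)-pantolactone, (3R)-3-hydroxy-4,4-dimethyloxolan-2-one | CC1(C)COC(=O)[C@@H]1O | starting material
2 | (3R)-4,4-dimethyloxolane-2,3-diol | CC1(C)COC(O)[C@@H]1O | intermediate
3 | 3-bromo-2-methylprop-1-ene | C=C(C)CBr | starting material
4 | (3R,4R)-2,2,6-trimethylhept-6-ene-1,3,4-triol | OCC(C)(C)[C@@H](O)[C@H](O)CC(C)=C | intermediate
5 | 2-[(4R,5R)-2,2-dimethyl-5-(2-methylprop-2-en-1-yl)-1,3-dioxolan-4-yl]-2-methylpropan-1-ol | OCC(C)(C)[C@H]1OC(C)(C)O[C@@H]1CC(C)=C | intermediate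
6 | 2-[(4R,5R)-2,2-dimethyl-5-(2-methylprop-2-en-1-yl)-1,3-dioxolan-4-yl]-2-methylpropanal | O=CC(C)(C)[C@H]1OC(C)(C)O[C@@H]1CC(C)=C | intermediate
7 | (E)-oxime of 6 | O/N=C/C(C)(C)[C@H]1OC(C)(C)O[C@@H]1CC(C)=C | intermediate
8 | nitrile oxide of 6 | [O-][N+]#CC(C)(C)[C@H]1OC(C)(C)O[C@@H]1CC(C)=C | intermediate
9 | (5R,6R)-5,6-(isopropylidenedioxy)-3a,7,7-trimethyl-3,3a,4,5,6,7-hexahydro-2,1-benzisoxazole | CC12CON=C1C(C)(C)[C@H]1OC(C)(C)O[C@@H]1C2 | intermediate
10 | (3R,4R)-6-(hydroxymethyl)-3,4-(isopropylidenedioxy)-2,2,6-trimethylcyclohexan-1-one | O=C1C(C)(CO)C[C@H]2OC(C)(C)O[C@@H]2C1(C)C | intermediate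
11 | (3R,4R)-3,4-(isopropylidenedioxy)-2,2,6-trimethylcyclohexan-1-one | O=C1C(C)C[C@H]2OC(C)(C)O[C@@H]2C1(C)C | intermediate
12 | (E)-3-methylpent-2-en-4-yn-1-ol | C#C/C(C)=C/CO | starting material
13 | dilithio derivative of 12 | [Li]C#C/C(C)=C/CO[Li] | intermediate
14 | (2E)-5-[(3R,4R)-1-hydroxy-3,4-(isopropylidenedioxy)-2,2,6-trimethylcyclohexyl]-3-methylpent-2-en-4-yn-1-ol | OC/C=C(C)/C#CC1(O)C(C)C[C@H]2OC(C)(C)O[C@@H]2C1(C)C | intermediate
15 | (2E,4E)-5-[(3R,4R)-1-hydroxy-3,4-(isopropylidenedioxy)-2,2,6-trimethylcyclohexyl]-3-methylpenta-2,4-dien-1-ol | OC/C=C(C)/C=C/C1(O)C(C)C[C@H]2OC(C)(C)O[C@@H]2C1(C)C | intermediate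
16 | [(2E,4E)-5-[(4R,5R)-4,5-dihydroxy-2,6,6-trimethylcyclohex-1-en-1-yl]-3-methylpenta-2,4-dien-1-yl]triphenylphosphonium bromide | CC1=C(/C=C/C(C)=C/C[P+](c2ccccc2)(c2ccccc2)c2ccccc2)C(C)(C)[C@@H](O)[C@H](O)C1.[Br-] | intermediate
17 | (2E,4E,6E)-2,7-dimethylocta-2,4,6-trienedial | O=C/C(C)=C/C=C/C=C(C)/C=O | starting material
18 | ylide of 16 | CC1=C(/C=C/C(C)=C/C=P(c2ccccc2)(c2ccccc2)c2ccccc2)C(C)(C)[C@@H](O)[C@H](O)C1 | intermediate
19 | all-E (2R,3R,2'R,3'R)-β,β-carotene-2,3,2',3'-tetrol (nostoxanthin) | CC1=C(/C=C/C(C)=C/C=C/C(C)=C/C=C/C=C(C)/C=C/C=C(C)/C=C/C2=C(C)C[C@@H](O)[C@H](O)C2(C)C)C(C)(C)[C@@H](O)[C@H](O)C1 | intermediate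
20 | (2R,3R,2'R,3'R)-2,3,2',3'-tetrahydroxy-β,β-carotene 3-(hydrogen sulfate) | CC1=C(/C=C/C(C)=C/C=C/C(C)=C/C=C/C=C(C)/C=C/C=C(C)/C=C/C2=C(C)C[C@@H](OS(=O)(=O)O)[C@H](O)C2(C)C)C(C)(C)[C@@H](O)[C@H](O)C1 | target

**Step count**

Total steps: 12. Longest linear sequence: 12 (from D-pantolactone; 3, 12 and 17 are bought).

**Steps most likely to fail and their fallbacks**

Step 2 (the hindered lactol may react slowly and the syn:anti ratio may be modest). The fallback sets out from 1 and comes back at 4. Compound 1 is etherified with 4-methoxybenzyl trichloroacetimidate and catalytic TfOH to (3R)-3-[(4-methoxybenzyl)oxy]-4,4-dimethyloxolan-2-one F1. i-Bu2AlH at −78 °C gives the lactol (3R)-3-[(4-methoxybenzyl)oxy]-4,4-dimethyloxolan-2-ol F2. Methallylmagnesium chloride with MgBr2·OEt2 in CH2Cl2/Et2O at −78 °C then adds to the α-alkoxy aldehyde form under Cram-chelate control to give (3R,4R)-3-[(4-methoxybenzyl)oxy]-2,2,6-trimethylhept-6-ene-1,4-diol F3. DDQ in wet CH2Cl2 followed by dilute AcOH removes the ether and returns triol 4.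

Step 6 (cyclisation onto a 1,1-disubstituted alkene across a trans-acetonide; the hindered imine of step 7 is a further hazard). The fallback sets out from 6 and comes back at 11, bypassing steps 5 to 7. Wittig methylenation of 6 (Ph3P=CH2 from Ph3PCH3Br and KOt-Bu) gives (4R,5R)-2,2-dimethyl-4-(2-methylbut-3-en-2-yl)-5-(2-methylprop-2-en-1-yl)-1,3-dioxolane F4. Ring-closing metathesis with the second-generation Grubbs catalyst (H2IMes)(PCy3)Cl2Ru=CHPh in toluene at 60 °C gives (3aR,7aR)-2,2,4,4,6-pentamethyl-3a,4,7,7a-tetrahydro-1,3-benzodioxole F5. Hydroboration–oxidation (BH3·THF; H2O2, NaOH) places the hydroxyl on the less substituted alkene carbon to give (3R,4R)-3,4-(isopropylidenedioxy)-2,2,6-trimethylcyclohexan-1-ol F6. Dess–Martin oxidation then gives ketone 11.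

Step 12 (mono- versus bis-sulfation is only statistical). The fallback sets out from 16 and 17 and comes back at 20, replacing steps 11 and 12. One equivalent of 16 with a threefold excess of 17 and NaOMe gives all-E (2R,3R)-2,3-dihydroxy-12'-apo-β-caroten-12'-al F7. SO3·pyridine sulfates its single unhindered 3-OH to the 3-(hydrogen sulfate) of that aldehyde F8. A second Wittig reaction of F8 (as its sodium salt) with 16 and NaOMe, then thermal isomerisation and acidification on the H+-form resin, gives 20.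

**Further compounds**

F1 | step 2 | (3R)-3-[(4-methoxybenzyl)oxy]-4,4-dimethyloxolan-2-one | CC1(C)COC(=O)[C@@H]1OCc1ccc(OC)cc1
F2 | step 2 | (3R)-3-[(4-methoxybenzyl)oxy]-4,4-dimethyloxolan-2-ol | CC1(C)COC(O)[C@@H]1OCc1ccc(OC)cc1
F3 | step 2 | (3R,4R)-3-[(4-methoxybenzyl)oxy]-2,2,6-trimethylhept-6-ene-1,4-diol | OCC(C)(C)[C@@H](OCc1ccc(OC)cc1)[C@H](O)CC(C)=C
F4 | step 6 | (4R,5R)-2,2-dimethyl-4-(2-methylbut-3-en-2-yl)-5-(2-methylprop-2-en-1-yl)-1,3-dioxolane | C=CC(C)(C)[C@H]1OC(C)(C)O[C@@H]1CC(C)=C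
F5 | step 6 | (3aR,7aR)-2,2,4,4,6-pentamethyl-3a,4,7,7a-tetrahydro-1,3-benzodioxole | CC1=CC(C)(C)[C@H]2OC(C)(C)O[C@@H]2C1
F6 | step 6 | (3R,4R)-3,4-(isopropylidenedioxy)-2,2,6-trimethylcyclohexan-1-ol | OC1C(C)C[C@H]2OC(C)(C)O[C@@H]2C1(C)C
F7 | step 12 | all-E (2R,3R)-2,3-dihydroxy-12'-apo-β-caroten-12'-al | CC1=C(/C=C/C(C)=C/C=C/C(C)=C/C=C/C=C(C)/C=O)C(C)(C)[C@@H](O)[C@H](O)C1
F8 | step 12 | all-E (2R,3R)-2,3-dihydroxy-12'-apo-β-caroten-12'-al 3-(hydrogen sulfate) | CC1=C(/C=C/C(C)=C/C=C/C(C)=C/C=C/C=C(C)/C=O)C(C)(C)[C@@H](O)[C@H](OS(=O)(=O)O)C1
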